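The route rests on cutting the C6–C7 bond together with the lactone O–C12 bond. The feature used is the fully substituted carbinol C7, which lies between the lactone carbinol C6 and the exocyclic C11=C13 alkene of the five-membered lactone ring. That pattern is what a γ-oxygenated 2-carbomethoxy allylboronate gives on adding to an aldehyde. In one operation dienal 11 (C1–C6, C9, C10) and the Z-configured γ-siloxy allylboronate 16 (C7, C8, C11–C13) are joined, C6 and C7 are set, and the lactone ring closes. The ten-membered carbocycle is closed afterwards between C8 and C9 by pinacol coupling, before angeloylation and deprotection.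

Key step: step 11

Remark: germacrane numbering is used throughout. The (R)-configured phosphoric acid is assumed to deliver the allyl unit to the Re face of the aldehyde, as it does with simple pinacol allylboronates; otherwise its enantiomer is used. C11 of the amine adducts 19–23, 26 and 27 is a temporary centre of undefined configuration.

Step 1
Reactants: 1 geraniol
Product: 2 geranyl 4-methoxybenzyl (PMB) ether
Conditions: NaH, PMBCl, Bu4NI (cat.), THF/DMF, 0 °C → rt
Reagents that add atoms: 4-methoxybenzyl chloride, COc1ccc(CCl)cc1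
Why: Williamson etherification of the primary allylic alkoxide installs a group that survives peracid, periodic acid, base and hydride and can later be removed oxidatively next to a silyl ether, which an acetate could not do because it would be lost in the ester reduction of step 5.

Step 2
Reactants: 2 geranyl PMB ether
Product: 3 racemic 6,7-epoxide of 2
Conditions: mCPBA (1.05 equiv), NaHCO3, CH2Cl2, −20 → 0 °C
Reagents that add atoms: 3-chloroperbenzoic acid, OOC(=O)c1cccc(Cl)c1
Why: Prilezhaev epoxidation should take the more electron-rich distal trisubstituted alkene, the 2,3-alkene being deactivated by the allylic oxygen; the epoxide configuration is irrelevant because this carbon is cleaved in step 3.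

Step 3
Reactants: 3 racemic 6,7-epoxide
Product: 4 (4E)-6-[(4-methoxybenzyl)oxy]-4-methylhex-4-enal
Conditions: HIO4·2H2O, THF/Et2O, 0 °C
Reagents that add atoms: none
Why: periodic acid hydrates the epoxide in the flask and cleaves the resulting glycol (Malaprade cleavage) to the aldehyde and acetone, conditions under which the PMB ether and the remaining trisubstituted alkene are inert.

Step 4
Reactants: 4 (4E)-6-[(4-methoxybenzyl)oxy]-4-methylhex-4-enal; 5 ethyl 2-[bis(2,2,2-trifluoroethoxy)phosphoryl]propanoate
Product: 7 ethyl (2Z,6E)-8-[(4-methoxybenzyl)oxy]-2,6-dimethylocta-2,6-dienoate, via potassium phosphonate carbanion 6 (not isolated)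
Conditions: 5, KN(SiMe3)2, 18-crown-6, THF, −78 °C; then 4, −78 °C
Reagents that add atoms: none
Why: Still–Gennari olefination, in which the electron-poor phosphonate adduct collapses fast and irreversibly under cation-free conditions, should give the Z-trisubstituted enoate (ester cis to the chain) and thereby fix the C1=C10 geometry of the target.

Step 5
Reactants: 7 ethyl (2Z,6E)-8-[(4-methoxybenzyl)oxy]-2,6-dimethylocta-2,6-dienoate
Product: 8 (2Z,6E)-8-[(4-methoxybenzyl)oxy]-2,6-dimethylocta-2,6-dien-1-ol
Conditions: i-Bu2AlH (2.5 equiv), CH2Cl2, −78 °C; aq. potassium sodium tartrate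
Reagents that add atoms: none
Why: 1,2-reduction of the conjugated ester by the aluminium hydride gives the allylic alcohol without touching the alkene geometry or the PMB ether.

Step 6
Reactants: 8 (2Z,6E)-8-[(4-methoxybenzyl)oxy]-2,6-dimethylocta-2,6-dien-1-ol
Product: 9 TBDPS ether of 8
Conditions: TBDPSCl, imidazole, CH2Cl2, 0 °C → rt
Reagents that add atoms: tert-butyl(chloro)diphenylsilane, CC(C)(C)[Si](Cl)(c1ccccc1)c1ccccc1
Why: imidazole-promoted silylation of the primary alcohol; the TBDPS group is chosen because it must survive the aqueous acid of step 13 and then be removable beside a tertiary TBS ether.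

Step 7
Reactants: 9 TBDPS ether of 8
Product: 10 (2E,6Z)-8-[(tert-butyldiphenylsilyl)oxy]-3,7-dimethylocta-2,6-dien-1-ol
Conditions: DDQ, CH2Cl2/pH 7 buffer (10:1), 0 °C
Reagents that add atoms: none
Why: oxidative PMB cleavage by hydride abstraction from the electron-rich benzylic position frees only the geranyl-end hydroxyl, since silyl ethers and isolated alkenes do not react with DDQ under buffered conditions.

Step 8
Reactants: 10 (2E,6Z)-8-[(tert-butyldiphenylsilyl)oxy]-3,7-dimethylocta-2,6-dien-1-ol
Product: 11 (2E,6Z)-8-[(tert-butyldiphenylsilyl)oxy]-3,7-dimethylocta-2,6-dienal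
Conditions: MnO2 (activated, excess), CH2Cl2, rt
Reagents that add atoms: none
Why: heterogeneous MnO2 oxidation is selective for the allylic alcohol, stops at the enal and keeps the E geometry.

Step 9
Reactants: 12 methyl 4,4-dimethoxy-3-oxobutanoate; 13 2-(iodomethyl)-4,4,5,5-tetramethyl-1,3,2-dioxaborolane
Product: 14 methyl 4,4-dimethoxy-3-oxo-2-[(4,4,5,5-tetramethyl-1,3,2-dioxaborolan-2-yl)methyl]butanoate (racemic)
Conditions: K2CO3, acetone, rt → 45 °C (12 in slight excess)
Reagents that add atoms: none
Why: C-alkylation of the stabilized β-keto ester enolate with the primary α-iodo boronate (SN2 assisted by boron) should give the mono-alkylated product, whose racemic centre is erased in step 10.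

Step 10
Reactants: 14 methyl 4,4-dimethoxy-3-oxo-2-[(4,4,5,5-tetramethyl-1,3,2-dioxaborolan-2-yl)methyl]butanoate
Product: 16 methyl (Z)-3-[(tert-butyldimethylsilyl)oxy]-4,4-dimethoxy-2-[(4,4,5,5-tetramethyl-1,3,2-dioxaborolan-2-yl)methyl]but-2-enoate, via lithium enolate 15 (not isolated)
Conditions: LiN(SiMe3)2, THF, −78 °C; then TBSOTf, −78 °C
Reagents that add atoms: tert-butyldimethylsilyl trifluoromethanesulfonate, CC(C)(C)[Si](C)(C)OS(=O)(=O)C(F)(F)F
Why: kinetic O-silylation of the lithium-chelated enolate, in which the ketone oxygen and the ester carbonyl are held cis, should give the Z-enol ether (siloxy cis to the ester and trans to the borylmethyl carbon) with the acetal untouched at low temperature.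

Step 11
Reactants: 11 (2E,6Z)-8-[(tert-butyldiphenylsilyl)oxy]-3,7-dimethylocta-2,6-dienal; 16 methyl (Z)-3-[(tert-butyldimethylsilyl)oxy]-4,4-dimethoxy-2-[(4,4,5,5-tetramethyl-1,3,2-dioxaborolan-2-yl)methyl]but-2-enoate
Product: 18 (6S,7R)-α-methylene-β-siloxy-γ-lactone, (4R,5S)-4-[(tert-butyldimethylsilyl)oxy]-5-{(1E,5Z)-7-[(tert-butyldiphenylsilyl)oxy]-2,6-dimethylhepta-1,5-dien-1-yl}-4-(dimethoxymethyl)-3-methylidenedihydrofuran-2(3H)-one, via open-chain pinacol borate 17 (not isolated)
Conditions: (R)-3,3′-bis(2,4,6-triisopropylphenyl)-1,1′-binaphthyl-2,2′-diyl hydrogen phosphate (10 mol %), 4 Å MS, toluene, −20 °C → rt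
Reagents that add atoms: none
Why: The phosphoric acid hydrogen-bonds to a boronate oxygen of 16 and to the formyl group of 11, and the γ-carbon C7 adds to the aldehyde carbon C6 through a closed six-membered chair (allylboration, SE2′ through boron); the closest known reaction is the acid-catalysed addition of 2-alkoxycarbonyl allylboronates to aldehydes with lactonization in the flask. The boron-bound C6 alkoxide of 17 then attacks the methyl ester C12 in a 5-exo-trig acyl substitution, expels the methoxyboronate and closes the five-membered lactone ring. In the chair the aldehyde chain and the siloxy group (trans to CH2B) are equatorial and C8 (cis to CH2B) is axial, so the Z geometry of 16 becomes the C6/C7 relationship with the siloxy group trans and C8 cis to the dienyl chain. Neither partner has a stereocentre, so the absolute configuration (Re-face attack, 6S) is set by the chiral phosphate pocket. The step needs 1,2-addition through the γ-carbon only, which the cyclic boron transition state secures, while the β,β-disubstituted, non-enolizable enal disfavours conjugate addition and aldol side reactions. Molecular sieves keep the silyl enol ether and the acetal from hydrolysis.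

Step 12
Reactants: 18 (6S,7R)-α-methylene-β-siloxy-γ-lactone
Product: 19 dimethylamine adduct of 18 (C13 carries NMe2, C11 is sp3; 6S,7R)
Conditions: Me2NH (2 M in THF, 3 equiv), MeOH, 0 °C → rt
Reagents that add atoms: dimethylamine, CNC
Why: aza-Michael addition of the secondary amine masks the C11=C13 alkene, which would otherwise be a radical acceptor in step 16; the protic medium protonates the transient enolate before the C7 siloxy group can be expelled, and the C11 centre so formed is temporary.

Step 13
Reactants: 19 dimethylamine adduct of 18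
Product: 20 C8 aldehyde (dimethoxymethyl group of 19 replaced by formyl; 6S,7R)
Conditions: TFA/H2O (1:1), CHCl3, 0 °C; aq. NaHCO3
Reagents that add atoms: water, O
Why: acid-catalysed acetal hydrolysis through the oxocarbenium ion is run while C9 is still an acid-stable TBDPS ether, so no ionizable free Z-allylic alcohol is present, and the tertiary TBS ether and the protonated amine adduct are stable to cold aqueous acid.

Step 14
Reactants: 20 C8 aldehyde
Product: 21 C9 alcohol (TBDPS ether of 20 cleaved; 6S,7R)
Conditions: HF·pyridine, pyridine, THF, 0 °C → rt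
Reagents that add atoms: none
Why: fluoride-mediated desilylation is selective for the unhindered primary allylic TBDPS ether over the tertiary, doubly flanked TBS ether, and the buffered medium leaves the non-enolizable C8 aldehyde untouched.

Step 15
Reactants: 21 C9 alcohol
Product: 22 dialdehyde (C8 formyl and C9 Z-enal; 6S,7R)
Conditions: MnO2 (activated, excess), CH2Cl2, rt, used at once
Reagents that add atoms: none
Why: MnO2 oxidizes only the allylic alcohol and, being neutral and heterogeneous, should keep the Z geometry of the α-methyl enal.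

Step 16
Reactants: 22 dialdehyde
Product: 23 amine-masked (6S,7S,8S,9R)-7-O-TBS-(1(10)Z,4E)-germacradien-6,12-olide-8,9-diol
Conditions: SmI2 (3 equiv), t-BuOH (2 equiv), THF (0.003 M, slow addition of 22), −78 → 0 °C; aq. NaHCO3
Reagents that add atoms: none
Why: reductive pinacol coupling, in which the conjugated C9 aldehyde is reduced to a samarium ketyl that adds to the samarium-bound C8 aldehyde under high dilution, closes the ten-membered carbocycle; the two metal-bound oxygens are expected to lie anti across the forming bond in a ring of this size (8,9-threo diol, 9R), and C9, tethered to C6, should attack C8 anti to the C7 siloxy group (polar Felkin–Anh arrangement, 8S), while the saturated amine-masked lactone offers the ketyl no acceptor.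

Step 17
Reactants: 23 amine-masked 8,9-diol; 24 angelic acid, (Z)-2-methylbut-2-enoic acid
Product: 26 amine-masked 9-O-angelate (6S,7S,8S,9R), via angelic 2,4,6-trichlorobenzoic mixed anhydride 25 (not isolated)
Conditions: 24, 2,4,6-trichlorobenzoyl chloride, Et3N, toluene, rt; then 23, 75 °C
Reagents that add atoms: none
Why: Yamaguchi esterification without nucleophilic pyridine catalyst transfers the angeloyl group without Z to E isomerization, and the allylic C9 hydroxyl reacts in preference to the C8 hydroxyl, which is shielded by the quaternary siloxy-bearing C7; any amine lost by retro-Michael reaction at this temperature only anticipates step 18.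

Step 18
Reactants: 26 amine-masked 9-O-angelate
Product: 28 7-O-TBS ether of the target (C11=C13 restored; 6S,7S,8S,9R), via trimethylammonium iodide 27 (not isolated)
Conditions: MeI, THF, rt; then aq. NaHCO3, EtOAc, rt
Reagents that add atoms: none
Why: exhaustive N-methylation followed by base-induced E1cB (Hofmann-type) loss of trimethylamine restores the exocyclic alkene, the ammonium being a far better leaving group than the C7 siloxy group, and with C9 already acylated no free C9 hydroxyl can add to the restored acceptor.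

Step 19
Reactants: 28 7-O-TBS ether of the target
Product: 29 CNP0303917.1, (6S,7S,8S,9R)-9-angeloyloxy-7,8-dihydroxy-(1(10)Z,4E)-germacra-1(10),4,11(13)-trien-6,12-olide
Conditions: HF·pyridine, THF, 0 °C → rt
Reagents that add atoms: none
Why: fluoride cleaves the tertiary TBS ether, helped by the neighbouring C8 hydroxyl, under buffered acidic conditions that avoid acyl migration and translactonization; it is done only after C11 is sp2 again, so retro-aldol cleavage at C7 is not possible, and no stereocentre is touched.

Compound list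
1 | geraniol, (2E)-3,7-dimethylocta-2,6-dien-1-ol | CC(C)=CCC/C(C)=C/CO | starting material
2 | geranyl 4-methoxybenzyl ether, 1-({[(2E)-3,7-dimethylocta-2,6-dien-1-yl]oxy}methyl)-4-methoxybenzene | CC(C)=CCC/C(C)=C/COCc1ccc(OC)cc1 | intermediate
3 | racemic 3-{(3E)-5-[(4-methoxybenzyl)oxy]-3-methylpent-3-en-1-yl}-2,2-dimethyloxirane | CC1(C)OC1CC/C(C)=C/COCc1ccc(OC)cc1 | intermediate
4 | (4E)-6-[(4-methoxybenzyl)oxy]-4-methylhex-4-enal | O=CCC/C(C)=C/COCc1ccc(OC)cc1 | intermediate
5 | ethyl 2-[bis(2,2,2-trifluoroethoxy)phosphoryl]propanoate (racemic) | CCOC(=O)C(C)P(=O)(OCC(F)(F)F)OCC(F)(F)F | starting material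
6 | potassium carbanion of 5 | [K+].CCOC(=O)[C-](C)P(=O)(OCC(F)(F)F)OCC(F)(F)F | intermediate (not isolated)
7 | ethyl (2Z,6E)-8-[(4-methoxybenzyl)oxy]-2,6-dimethylocta-2,6-dienoate | CCOC(=O)/C(C)=C\CC/C(C)=C/COCc1ccc(OC)cc1 | intermediate
8 | (2Z,6E)-8-[(4-methoxybenzyl)oxy]-2,6-dimethylocta-2,6-dien-1-ol | OC/C(C)=C\CC/C(C)=C/COCc1ccc(OC)cc1 | intermediate
9 | tert-butyl({(2Z,6E)-8-[(4-methoxybenzyl)oxy]-2,6-dimethylocta-2,6-dien-1-yl}oxy)diphenylsilane | CC(C)(C)[Si](c1ccccc1)(c1ccccc1)OC/C(C)=C\CC/C(C)=C/COCc1ccc(OC)cc1 | intermediate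
10 | (2E,6Z)-8-[(tert-butyldiphenylsilyl)oxy]-3,7-dimethylocta-2,6-dien-1-ol | CC(C)(C)[Si](c1ccccc1)(c1ccccc1)OC/C(C)=C\CC/C(C)=C/CO | intermediate
11 | (2E,6Z)-8-[(tert-butyldiphenylsilyl)oxy]-3,7-dimethylocta-2,6-dienal | O=C/C=C(\C)CC/C=C(/C)CO[Si](c1ccccc1)(c1ccccc1)C(C)(C)C | intermediate
12 | methyl 4,4-dimethoxy-3-oxobutanoate | COC(OC)C(=O)CC(=O)OC | starting material
13 | 2-(iodomethyl)-4,4,5,5-tetramethyl-1,3,2-dioxaborolane | ICB1OC(C)(C)C(C)(C)O1 | starting material
14 | methyl 4,4-dimethoxy-3-oxo-2-[(4,4,5,5-tetramethyl-1,3,2-dioxaborolan-2-yl)methyl]butanoate (racemic) | COC(OC)C(=O)C(CB1OC(C)(C)C(C)(C)O1)C(=O)OC | intermediate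
15 | lithium (Z)-enolate of 14 (enolate oxygen cis to the ester) | [Li+].COC(OC)/C([O-])=C(\CB1OC(C)(C)C(C)(C)O1)C(=O)OC | intermediate (not isolated)
16 | methyl (Z)-3-[(tert-butyldimethylsilyl)oxy]-4,4-dimethoxy-2-[(4,4,5,5-tetramethyl-1,3,2-dioxaborolan-2-yl)methyl]but-2-enoate | COC(=O)/C(CB1OC(C)(C)C(C)(C)O1)=C(\O[Si](C)(C)C(C)(C)C)C(OC)OC | intermediate
17 | methyl (3R,4S,5E,9Z)-3-[(tert-butyldimethylsilyl)oxy]-11-[(tert-butyldiphenylsilyl)oxy]-3-(dimethoxymethyl)-6,10-dimethyl-2-methylidene-4-[(4,4,5,5-tetramethyl-1,3,2-dioxaborolan-2-yl)oxy]undeca-5,9-dienoate | C=C(C(=O)OC)[C@](O[Si](C)(C)C(C)(C)C)(C(OC)OC)[C@@H](OB1OC(C)(C)C(C)(C)O1)/C=C(\C)CC/C=C(/C)CO[Si](c1ccccc1)(c1ccccc1)C(C)(C)C | intermediate (not isolated)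
18 | (4R,5S)-4-[(tert-butyldimethylsilyl)oxy]-5-{(1E,5Z)-7-[(tert-butyldiphenylsilyl)oxy]-2,6-dimethylhepta-1,5-dien-1-yl}-4-(dimethoxymethyl)-3-methylidenedihydrofuran-2(3H)-one (6S,7R; siloxy trans and C8 cis to the dienyl chain) | C=C1C(=O)O[C@@H](/C=C(\C)CC/C=C(/C)CO[Si](c2ccccc2)(c2ccccc2)C(C)(C)C)[C@@]1(O[Si](C)(C)C(C)(C)C)C(OC)OC | intermediate
19 | dimethylamine adduct of 18: 3-[(dimethylamino)methyl] lactone, (4R,5S), C3 (C11) undefined | CN(C)CC1C(=O)O[C@@H](/C=C(\C)CC/C=C(/C)CO[Si](c2ccccc2)(c2ccccc2)C(C)(C)C)[C@@]1(O[Si](C)(C)C(C)(C)C)C(OC)OC | intermediate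
20 | C8 aldehyde: as 19 with formyl in place of dimethoxymethyl (6S,7R) | CN(C)CC1C(=O)O[C@@H](/C=C(\C)CC/C=C(/C)CO[Si](c2ccccc2)(c2ccccc2)C(C)(C)C)[C@@]1(O[Si](C)(C)C(C)(C)C)C=O | intermediate
21 | C9 alcohol: as 20 with free primary Z-allylic hydroxyl (6S,7R) | CN(C)CC1C(=O)O[C@@H](/C=C(\C)CC/C=C(/C)CO)[C@@]1(O[Si](C)(C)C(C)(C)C)C=O | intermediate
22 | dialdehyde: as 21 with the C9 alcohol oxidized to the Z-enal (6S,7R) | CN(C)CC1C(=O)O[C@@H](/C=C(\C)CC/C=C(/C)C=O)[C@@]1(O[Si](C)(C)C(C)(C)C)C=O | intermediate
23 | (6S,7S,8S,9R)-7-[(tert-butyldimethylsilyl)oxy]-13-(dimethylamino)-8,9-dihydroxy-(1(10)Z,4E)-germacra-1(10),4-dien-6,12-olide, C11 undefined | CN(C)CC1C(=O)O[C@H]2/C=C(\C)CC/C=C(/C)[C@@H](O)[C@H](O)[C@@]12O[Si](C)(C)C(C)(C)C | intermediate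
24 | angelic acid, (Z)-2-methylbut-2-enoic acid | C/C=C(/C)C(=O)O | starting material
25 | (Z)-2-methylbut-2-enoic 2,4,6-trichlorobenzoic anhydride | C/C=C(/C)C(=O)OC(=O)c1c(Cl)cc(Cl)cc1Cl | intermediate (not isolated)
26 | 9-O-angelate of 23 (6S,7S,8S,9R), C11 undefined | CN(C)CC1C(=O)O[C@H]2/C=C(\C)CC/C=C(/C)[C@@H](OC(=O)/C(C)=C\C)[C@H](O)[C@@]12O[Si](C)(C)C(C)(C)C | intermediate
27 | N-methyl quaternary ammonium iodide of 26 | C[N+](C)(C)CC1C(=O)O[C@H]2/C=C(\C)CC/C=C(/C)[C@@H](OC(=O)/C(C)=C\C)[C@H](O)[C@@]12O[Si](C)(C)C(C)(C)C.[I-] | intermediate (not isolated)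
28 | (6S,7S,8S,9R)-9-angeloyloxy-7-[(tert-butyldimethylsilyl)oxy]-8-hydroxy-(1(10)Z,4E)-germacra-1(10),4,11(13)-trien-6,12-olide | C=C1C(=O)O[C@H]2/C=C(\C)CC/C=C(/C)[C@@H](OC(=O)/C(C)=C\C)[C@H](O)[C@@]12O[Si](C)(C)C(C)(C)C | intermediate
29 | CNP0303917.1, (6S,7S,8S,9R)-9-angeloyloxy-7,8-dihydroxy-(1(10)Z,4E)-germacra-1(10),4,11(13)-trien-6,12-olide | C=C1C(=O)O[C@H]2/C=C(\C)CC/C=C(/C)[C@@H](OC(=O)/C(C)=C\C)[C@H](O)[C@@]12O | target

Total steps: 19. Longest linear sequence: 17 steps (steps 1–8 and 11–19, from geraniol).

Steps most likely to fail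

1. Step 11. The weak chiral acid may not activate the electron-poor, fully substituted allylboronate enough, or the aldehyde faces may be poorly discriminated. The fallback moves stereocontrol from the catalyst to the reagent and uses Lewis-acid activation, both established for this reagent class. It sets out from 12 and comes back at 18. Keto ester 12 is transesterified with 8-phenylmenthol (enantiomer chosen for the 6S configuration of 18; toluene, reflux, methanol distilled off) to the 8-phenylmenthyl keto ester F1. This is alkylated with 13 (K2CO3, acetone) to the borylmethyl keto ester F2 and silylated as in step 10 to the Z-enol ether boronate with the auxiliary ester F3. Addition of F3 to dienal 11 under Sc(OTf)3 catalysis (toluene, −40 °C) should give the open-chain borate F4 with the aldehyde face chosen by the auxiliary. Warming with a trace of p-TsOH closes the lactone, releases the auxiliary and gives 18. One calibration run settles the sense of induction.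

2. Step 16. The ring may close through an oxygen-syn, samarium-chelated arrangement and give the wrong configuration at C9, with intermolecular coupling as a further loss. The fallback sets the C9 centre after the ring is closed, by an inverting esterification in place of a retentive one. It sets out from 22 and comes back at 26. The same reductive coupling delivers the 8,9-erythro diol, the (6S,7S,8S,9S)-epimer of 23 F5. Mitsunobu esterification of its less hindered allylic C9 hydroxyl with angelic acid 24 (PPh3, diisopropyl azodicarboxylate, toluene, 0 °C) inverts C9 and installs the angelate in one operation, giving 26. Any threo diol 23 formed alongside is taken through step 17, so both epimers converge.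

3. Step 10. The enolate oxygen may bind to the neighbouring boron and not to lithium, so that the enolate geometry is lost and the E-enol ether forms; after step 11 this would give the C7 epimer. The fallback fixes the alkene geometry before boron is introduced. It sets out from 12 and comes back at 16. Keto ester 12 is silylated through its lithium chelate (LiN(SiMe3)2, THF, −78 °C; TBSOTf) to methyl (Z)-3-[(tert-butyldimethylsilyl)oxy]-4,4-dimethoxybut-2-enoate F6, whose geometry can be checked and purified at this trisubstituted stage. α-Deprotonation with lithium 2,2,6,6-tetramethylpiperidide (THF, −95 °C) gives the configurationally retained α-lithio acrylate F7. Addition of 13 forms the boron ate complex F8, whose 1,2-shift with loss of iodide (Matteson homologation of an alkenyl metal) should give 16 with the borylmethyl carbon in the place of the former vinyl hydrogen.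

Further compounds
F1 | step 11 | 8-phenylmenthyl 4,4-dimethoxy-3-oxobutanoate (one enantiomer; the structures of F1–F4 do not show the hand of the auxiliary) | CC1CCC(C(C1)OC(=O)CC(=O)C(OC)OC)C(C)(C)c1ccccc1
F2 | step 11 | 8-phenylmenthyl 4,4-dimethoxy-3-oxo-2-[(4,4,5,5-tetramethyl-1,3,2-dioxaborolan-2-yl)methyl]butanoate (C2 epimers) | CC1CCC(C(C1)OC(=O)C(CB2OC(C)(C)C(C)(C)O2)C(=O)C(OC)OC)C(C)(C)c1ccccc1
F3 | step 11 | 8-phenylmenthyl (Z)-3-[(tert-butyldimethylsilyl)oxy]-4,4-dimethoxy-2-[(4,4,5,5-tetramethyl-1,3,2-dioxaborolan-2-yl)methyl]but-2-enoate | CC1CCC(C(C1)OC(=O)/C(CB2OC(C)(C)C(C)(C)O2)=C(\O[Si](C)(C)C(C)(C)C)C(OC)OC)C(C)(C)c1ccccc1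
F4 | step 11 | 8-phenylmenthyl ester analogue of borate 17 (3R,4S) | CC1CCC(C(C1)OC(=O)C(=C)[C@](O[Si](C)(C)C(C)(C)C)(C(OC)OC)[C@@H](OB2OC(C)(C)C(C)(C)O2)/C=C(\C)CC/C=C(/C)CO[Si](c2ccccc2)(c2ccccc2)C(C)(C)C)C(C)(C)c1ccccc1
F5 | step 16 | (6S,7S,8S,9S)-7-[(tert-butyldimethylsilyl)oxy]-13-(dimethylamino)-8,9-dihydroxy-(1(10)Z,4E)-germacra-1(10),4-dien-6,12-olide (C9 epimer of 23) | CN(C)CC1C(=O)O[C@H]2/C=C(\C)CC/C=C(/C)[C@H](O)[C@H](O)[C@@]12O[Si](C)(C)C(C)(C)C
F6 | step 10 | methyl (Z)-3-[(tert-butyldimethylsilyl)oxy]-4,4-dimethoxybut-2-enoate | COC(=O)/C=C(\O[Si](C)(C)C(C)(C)C)C(OC)OC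
F7 | step 10 | methyl (Z)-3-[(tert-butyldimethylsilyl)oxy]-2-lithio-4,4-dimethoxybut-2-enoate | COC(=O)/C([Li])=C(\O[Si](C)(C)C(C)(C)C)C(OC)OC
F8 | step 10 | lithium alkenyl(iodomethyl)pinacolborate from F7 and 13 | [Li+].COC(=O)/C(=C(/C(OC)OC)O[Si](C)(C)C(C)(C)C)[B-]1(CI)OC(C)(C)C(C)(C)O1
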